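**Plan**
Numbering follows the 1,2-dihydronaphthalene. Ring B is C1, C2, C3, C4, C4a, C8a and the benzo ring is C4a, C5, C6, C7, C8, C8a. The two rings have only the bond C4a–C8a in common, and C5 and C8 are plain CH.
Retrosynthesis: C6–O and C7–O go back to C–B bonds, then C4a–C8a, C5–C6 and C7–C8 are cut together. Because of the shared bond this opens both rings and leaves C4a≡C5 and C8a≡C8 as terminal alkynes on the acyclic chain C1–C2–C3=C4 (Z), beside a C6≡C7 diborylalkyne.
The chain is then cut at C4a–C5 (aldehyde homologation), C3–CH3 (cuprate), C3–C4 (dibromo-olefination), C2–CH3 (enolate methylation) and C1–C8a (conjugate alkynylation), back to veratraldehyde and Meldrum's acid.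
Forward: the chain grows linearly from C1 to C5 (steps 1–13), ring B and the benzo ring arise in one operation (step 14), and two steps turn C–B into C–OMe.
Stereochemistry: C1 (R) comes from a ligand-controlled rhodium alkynylation, C2 (S) from an oxazolidinone-controlled methylation, and the Z-alkene from a syn carbocupration. The ring-forming step creates no stereocentre and carries the trans C1/C2 relationship through.

Key step: step 14

Assumption: the (S)-bisphosphine in step 2 is taken to deliver the alkynyl group to the face of the arylidene acceptor that gives the R-configured adduct. If the sense of induction is the opposite one, the (R)-ligand is used and nothing else changes.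

Step 1
Reactants: 1 veratraldehyde (3,4-dimethoxybenzaldehyde); 2 Meldrum's acid (2,2-dimethyl-1,3-dioxane-4,6-dione)
Product: 3 5-(3,4-dimethoxybenzylidene)-2,2-dimethyl-1,3-dioxane-4,6-dione
Conditions: pyrrolidine (10 mol %), AcOH (10 mol %), toluene, rt
Reagents that add atoms: none
Why: Knoevenagel condensation of a non-enolisable aromatic aldehyde with the strongly C–H acidic Meldrum's acid should be fast under amine/acid catalysis, and the symmetric acceptor raises no E/Z question.

Step 2
Reactants: 3 5-(3,4-dimethoxybenzylidene)-2,2-dimethyl-1,3-dioxane-4,6-dione; 4 trimethylsilylacetylene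
Product: 5 5-[(1R)-1-(3,4-dimethoxyphenyl)-3-(trimethylsilyl)prop-2-yn-1-yl]-2,2-dimethyl-1,3-dioxane-4,6-dione
Conditions: 4 (3 equiv), [Rh(acac)(C2H4)2] (5 mol %), (S)-3,5-xylyl-MeO-BIPHEP (6 mol %), ClCH2CH2Cl, rt
Reagents that add atoms: none
Why: Rhodium-catalysed enantioselective conjugate alkynylation of 5-arylidene Meldrum's acids, in which an alkynylrhodium(I) species adds 1,4 to the doubly activated alkene, the C2-symmetric bisphosphine blocks one face of the benzylic carbon and so sets C1 as R, and the bulky silyl group holds back alkyne dimerisation.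

Step 3
Reactants: 5 5-[(1R)-1-(3,4-dimethoxyphenyl)-3-(trimethylsilyl)prop-2-yn-1-yl]-2,2-dimethyl-1,3-dioxane-4,6-dione
Product: 6 (3R)-3-(3,4-dimethoxyphenyl)-5-(trimethylsilyl)pent-4-ynoic acid
Conditions: DMF–H2O (10:1), 100 °C
Reagents that add atoms: water, O
Why: Hydrolytic opening of the Meldrum's acid ring followed by thermal decarboxylation of the malonic acid runs without added acid or base, so neither the C(sp)–Si bond nor the benzylic stereocentre should be touched.

Step 4
Reactants: 6 (3R)-3-(3,4-dimethoxyphenyl)-5-(trimethylsilyl)pent-4-ynoic acid; 7 (S)-4-benzyl-1,3-oxazolidin-2-one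
Product: 9 (4S)-4-benzyl-3-[(3R)-3-(3,4-dimethoxyphenyl)-5-(trimethylsilyl)pent-4-ynoyl]-1,3-oxazolidin-2-one, via mixed pivalic anhydride 8 (not isolated)
Conditions: PivCl, Et3N, THF, −20 °C; then LiCl, 7, −20 °C → rt
Reagents that add atoms: pivaloyl chloride, CC(C)(C)C(=O)Cl (its acyl group stays only in 8)
Why: N-acylation of an Evans oxazolidinone through the mixed anhydride with LiCl/Et3N needs no strong base, and the nucleophile attacks the less hindered carbonyl group of the anhydride.

Step 5
Reactants: 9 (4S)-4-benzyl-3-[(3R)-3-(3,4-dimethoxyphenyl)-5-(trimethylsilyl)pent-4-ynoyl]-1,3-oxazolidin-2-one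
Product: 11 (4S)-4-benzyl-3-[(2S,3R)-3-(3,4-dimethoxyphenyl)-2-methyl-5-(trimethylsilyl)pent-4-ynoyl]-1,3-oxazolidin-2-one, via sodium Z-enolate 10 (not isolated)
Conditions: NaHMDS (1.1 equiv), THF, −78 °C; MeI (5 equiv), −78 °C
Reagents that add atoms: iodomethane, CI; sodium hexamethyldisilazide, C[Si](C)(C)[N-][Si](C)(C)C.[Na+] (its sodium stays only in 10)
Why: Evans asymmetric alkylation, in which the chelated Z-enolate is methylated on the face away from the benzyl group, so that C2 is set as S under auxiliary control and methyl and aryl come out in the relationship that is trans in ring B.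

Step 6
Reactants: 11 (4S)-4-benzyl-3-[(2S,3R)-3-(3,4-dimethoxyphenyl)-2-methyl-5-(trimethylsilyl)pent-4-ynoyl]-1,3-oxazolidin-2-one
Product: 12 (2S,3R)-3-(3,4-dimethoxyphenyl)-2-methyl-5-(trimethylsilyl)pent-4-yn-1-ol
Conditions: LiBH4, H2O (1 equiv), Et2O, 0 °C
Reagents that add atoms: none
Why: Reductive cleavage of an N-acyloxazolidinone with lithium borohydride attacks the exocyclic carbonyl group, releases the auxiliary for re-use and is not basic enough to epimerise C2.

Step 7
Reactants: 12 (2S,3R)-3-(3,4-dimethoxyphenyl)-2-methyl-5-(trimethylsilyl)pent-4-yn-1-ol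
Product: 13 (2S,3R)-3-(3,4-dimethoxyphenyl)-2-methyl-5-(trimethylsilyl)pent-4-ynal
Conditions: TEMPO (10 mol %), PhI(OAc)2 (1.1 equiv), CH2Cl2, rt
Reagents that add atoms: none
Why: Oxoammonium (TEMPO) oxidation of a primary alcohol stops at the aldehyde and is base-free, so the alpha stereocentre C2 should keep its configuration.

Step 8
Reactants: 13 (2S,3R)-3-(3,4-dimethoxyphenyl)-2-methyl-5-(trimethylsilyl)pent-4-ynal
Product: 14 [(3R,4S)-6,6-dibromo-3-(3,4-dimethoxyphenyl)-4-methylhex-5-en-1-yn-1-yl]trimethylsilane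
Conditions: CBr4 (2 equiv), PPh3 (4 equiv), CH2Cl2, 0 °C
Reagents that add atoms: tetrabromomethane, BrC(Br)(Br)Br
Why: Ramirez dibromo-olefination (first stage of the Corey–Fuchs sequence) is a fast Wittig-type reaction under non-basic conditions that adds C4 without endangering the alpha-branched aldehyde.

Step 9
Reactants: 14 [(3R,4S)-6,6-dibromo-3-(3,4-dimethoxyphenyl)-4-methylhex-5-en-1-yn-1-yl]trimethylsilane
Product: 16 methyl (4S,5R)-5-(3,4-dimethoxyphenyl)-4-methyl-7-(trimethylsilyl)hepta-2,6-diynoate, via lithium acetylide 15 (not isolated)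
Conditions: n-BuLi (2.05 equiv), THF, −78 °C; ClCO2Me, −78 → 0 °C
Reagents that add atoms: methyl chloroformate, COC(=O)Cl; n-butyllithium, [Li]CCCC (its lithium stays only in 15)
Why: Second stage of the Corey–Fuchs sequence, in which bromine–lithium exchange and Fritsch–Buttenberg–Wiechell rearrangement give the acetylide, which is acylated in the same flask; both are much faster at −78 °C than deprotonation at C1 or attack at silicon.

Step 10
Reactants: 16 methyl (4S,5R)-5-(3,4-dimethoxyphenyl)-4-methyl-7-(trimethylsilyl)hepta-2,6-diynoate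
Product: 17 methyl (2Z,4S,5R)-5-(3,4-dimethoxyphenyl)-3,4-dimethyl-7-(trimethylsilyl)hept-2-en-6-ynoate
Conditions: Me2CuLi (from CuI and 2 MeLi, 1.5 equiv), THF, −78 °C; MeOH at −78 °C, then aq NH4Cl
Reagents that add atoms: methyllithium (delivered as Me2CuLi), [Li]C
Why: Conjugate addition of a Gilman reagent to a 2-alkynoate is a stereospecific syn carbocupration at −78 °C in THF, so protonation with retention places the new methyl group cis to H-4 and C2 cis to the ester carbon (Z), while the low temperature keeps the alkenylcuprate from equilibrating through the allenolate.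

Step 11
Reactants: 17 methyl (2Z,4S,5R)-5-(3,4-dimethoxyphenyl)-3,4-dimethyl-7-(trimethylsilyl)hept-2-en-6-ynoate
Product: 18 (2Z,4S,5R)-5-(3,4-dimethoxyphenyl)-3,4-dimethyl-7-(trimethylsilyl)hept-2-en-6-yn-1-ol
Conditions: DIBAL-H (2.5 equiv), CH2Cl2, −78 °C; Rochelle salt work-up
Reagents that add atoms: none
Why: DIBAL-H reduces enoates cleanly in the 1,2-sense to allylic alcohols without changing the alkene geometry, and hydroalumination of the silylalkyne does not compete at −78 °C.

Step 12
Reactants: 18 (2Z,4S,5R)-5-(3,4-dimethoxyphenyl)-3,4-dimethyl-7-(trimethylsilyl)hept-2-en-6-yn-1-ol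
Product: 19 (2Z,4S,5R)-5-(3,4-dimethoxyphenyl)-3,4-dimethyl-7-(trimethylsilyl)hept-2-en-6-ynal
Conditions: TEMPO (10 mol %), PhI(OAc)2 (1.1 equiv), MeCN–pH 7 buffer, 0 °C
Reagents that add atoms: none
Why: Buffered oxoammonium (TEMPO) oxidation is an established way to turn Z-configured 3-methylallylic alcohols into Z-enals without Z/E isomerisation, because no strong acid, base or radical chain is involved.

Step 13
Reactants: 19 (2Z,4S,5R)-5-(3,4-dimethoxyphenyl)-3,4-dimethyl-7-(trimethylsilyl)hept-2-en-6-ynal
Product: 21 (3Z,5S,6S)-6-(3,4-dimethoxyphenyl)-4,5-dimethyloct-3-ene-1,7-diyne, via C8-silylated enediyne 20 (not isolated)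
Conditions: TMSCHN2 (1.2 equiv), n-BuLi (1.2 equiv), THF, −78 °C, then 19, −78 → 0 °C; then MeOH, K2CO3 (0.3 equiv), 0 °C → rt
Reagents that add atoms: (trimethylsilyl)diazomethane, C[Si](C)(C)C=[N+]=[N-]
Why: Colvin rearrangement (addition of the lithiated diazo compound, Peterson-type loss of silanolate, loss of N2 and 1,2-hydrogen shift of the alkylidene carbene) adds C5 at low temperature with the alkene geometry retained, and mild methanolysis of the C(sp)–Si bond then frees the second terminal alkyne without being basic enough to deprotonate C1.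

Step 14
Reactants: 21 (3Z,5S,6S)-6-(3,4-dimethoxyphenyl)-4,5-dimethyloct-3-ene-1,7-diyne; 22 bis(pinacolato)acetylene (1,2-bis(4,4,5,5-tetramethyl-1,3,2-dioxaborolan-2-yl)ethyne)
Product: 23 2,2'-[(5R,6S)-5-(3,4-dimethoxyphenyl)-6,7-dimethyl-5,6-dihydronaphthalene-2,3-diyl]bis(4,4,5,5-tetramethyl-1,3,2-dioxaborolane) (the 6,7-diboryl analogue of the target; 1R,2S in target numbering)
Conditions: 22 (3 equiv), CpCo(CO)2 (20 mol %), toluene, reflux, visible-light irradiation, Ar; 21 added by syringe pump over 10 h
Reagents that add atoms: none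
Why: CpCo, freed from CO by heat and light, binds both alkynes of 21 and couples them oxidatively to a cobaltacyclopentadiene (bond C4a–C8a), after which 22 coordinates and inserts or adds in a [4+2] sense (bonds C5–C6 and C7–C8) and reductive elimination releases 23 and CpCo. The closest known reaction type is the cobalt-catalysed [2+2+2] co-cyclotrimerisation of α,ω-diynes with bulky symmetric alkynes such as bis(trimethylsilyl)acetylene, which has been extended to alkynylboronates including 22. Ring B closes in the intramolecular oxidative coupling, where the four-atom tether C1–C2–C3=C4 ends up in a six-membered carbocycle fused to the metallacycle, and the benzo ring closes in the intermolecular stage by uptake of the third alkyne and C–C reductive elimination. No stereocentre is formed: C1 and C2 are spectators under neutral, non-ionising conditions, and the Z-alkene simply becomes the endocyclic C3=C4 bond. The step needs chemoselectivity for diyne plus monoyne over self-reaction of 21, which is secured by the Z-alkene holding the two alkynes within bonding distance, by the low stationary concentration of 21, and by an excess of 22, which is too hindered to trimerise on its own. Regiochemistry is no issue, because 22 is symmetric and the tether fixes the orientation of the diyne.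

Step 15
Reactants: 23 2,2'-[(5R,6S)-5-(3,4-dimethoxyphenyl)-6,7-dimethyl-5,6-dihydronaphthalene-2,3-diyl]bis(4,4,5,5-tetramethyl-1,3,2-dioxaborolane)
Product: 24 (5R,6S)-5-(3,4-dimethoxyphenyl)-6,7-dimethyl-5,6-dihydronaphthalene-2,3-diol
Conditions: 30 % aq H2O2, aq NaOH, THF, 0 °C, Ar; then 1 M HCl
Reagents that add atoms: hydrogen peroxide, OO
Why: Oxidation of arylboronic esters with basic hydrogen peroxide proceeds by 1,2-migration of the aryl group from boron to oxygen at both positions, the unactivated trisubstituted alkene is inert to the nucleophilic oxidant, and exclusion of air with early acidification protects the catechol.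

Step 16
Reactants: 24 (5R,6S)-5-(3,4-dimethoxyphenyl)-6,7-dimethyl-5,6-dihydronaphthalene-2,3-diol
Product: 25 (1R,2S)-1-(3,4-dimethoxyphenyl)-6,7-dimethoxy-2,3-dimethyl-1,2-dihydronaphthalene (target)
Conditions: MeI (4 equiv), K2CO3 (4 equiv), acetone, reflux, Ar
Reagents that add atoms: iodomethane, CI
Why: Williamson ether synthesis on both phenolic oxygens needs only carbonate as base, which is far too weak to deprotonate the benzylic C1–H.

**Compound list**
1 | veratraldehyde (3,4-dimethoxybenzaldehyde) | COc1ccc(C=O)cc1OC | starting material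
2 | Meldrum's acid (2,2-dimethyl-1,3-dioxane-4,6-dione) | CC1(C)OC(=O)CC(=O)O1 | starting material
3 | 5-(3,4-dimethoxybenzylidene)-2,2-dimethyl-1,3-dioxane-4,6-dione | COc1ccc(C=C2C(=O)OC(C)(C)OC2=O)cc1OC | intermediate
4 | trimethylsilylacetylene | C#C[Si](C)(C)C | starting material
5 | 5-[(1R)-1-(3,4-dimethoxyphenyl)-3-(trimethylsilyl)prop-2-yn-1-yl]-2,2-dimethyl-1,3-dioxane-4,6-dione | COc1ccc([C@@H](C2C(=O)OC(C)(C)OC2=O)C#C[Si](C)(C)C)cc1OC | intermediate
6 | (3R)-3-(3,4-dimethoxyphenyl)-5-(trimethylsilyl)pent-4-ynoic acid | COc1ccc([C@@H](CC(=O)O)C#C[Si](C)(C)C)cc1OC | intermediate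
7 | (S)-4-benzyl-1,3-oxazolidin-2-one | O=C1N[C@@H](Cc2ccccc2)CO1 | starting material
8 | mixed anhydride of 6 with pivalic acid (not isolated) | COc1ccc([C@@H](CC(=O)OC(=O)C(C)(C)C)C#C[Si](C)(C)C)cc1OC | intermediate
9 | (4S)-4-benzyl-3-[(3R)-3-(3,4-dimethoxyphenyl)-5-(trimethylsilyl)pent-4-ynoyl]-1,3-oxazolidin-2-one | COc1ccc([C@@H](CC(=O)N2C(=O)OC[C@@H]2Cc3ccccc3)C#C[Si](C)(C)C)cc1OC | intermediate
10 | sodium Z-enolate of 9 (not isolated) | COc1ccc([C@@H](/C=C(\[O-])N2C(=O)OC[C@@H]2Cc3ccccc3)C#C[Si](C)(C)C)cc1OC.[Na+] | intermediate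
11 | (4S)-4-benzyl-3-[(2S,3R)-3-(3,4-dimethoxyphenyl)-2-methyl-5-(trimethylsilyl)pent-4-ynoyl]-1,3-oxazolidin-2-one | COc1ccc([C@@H]([C@H](C)C(=O)N2C(=O)OC[C@@H]2Cc3ccccc3)C#C[Si](C)(C)C)cc1OC | intermediate
12 | (2S,3R)-3-(3,4-dimethoxyphenyl)-2-methyl-5-(trimethylsilyl)pent-4-yn-1-ol | COc1ccc([C@@H]([C@H](C)CO)C#C[Si](C)(C)C)cc1OC | intermediate
13 | (2S,3R)-3-(3,4-dimethoxyphenyl)-2-methyl-5-(trimethylsilyl)pent-4-ynal | COc1ccc([C@@H]([C@H](C)C=O)C#C[Si](C)(C)C)cc1OC | intermediate
14 | [(3R,4S)-6,6-dibromo-3-(3,4-dimethoxyphenyl)-4-methylhex-5-en-1-yn-1-yl]trimethylsilane | COc1ccc([C@@H]([C@H](C)C=C(Br)Br)C#C[Si](C)(C)C)cc1OC | intermediate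
15 | lithium acetylide formed from 14 (not isolated) | COc1ccc([C@@H]([C@H](C)C#C[Li])C#C[Si](C)(C)C)cc1OC | intermediate
16 | methyl (4S,5R)-5-(3,4-dimethoxyphenyl)-4-methyl-7-(trimethylsilyl)hepta-2,6-diynoate | COc1ccc([C@@H]([C@H](C)C#CC(=O)OC)C#C[Si](C)(C)C)cc1OC | intermediate
17 | methyl (2Z,4S,5R)-5-(3,4-dimethoxyphenyl)-3,4-dimethyl-7-(trimethylsilyl)hept-2-en-6-ynoate | COc1ccc([C@@H]([C@H](C)/C(C)=C\C(=O)OC)C#C[Si](C)(C)C)cc1OC | intermediate
18 | (2Z,4S,5R)-5-(3,4-dimethoxyphenyl)-3,4-dimethyl-7-(trimethylsilyl)hept-2-en-6-yn-1-ol | COc1ccc([C@@H]([C@H](C)/C(C)=C\CO)C#C[Si](C)(C)C)cc1OC | intermediate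
19 | (2Z,4S,5R)-5-(3,4-dimethoxyphenyl)-3,4-dimethyl-7-(trimethylsilyl)hept-2-en-6-ynal | COc1ccc([C@@H]([C@H](C)/C(C)=C\C=O)C#C[Si](C)(C)C)cc1OC | intermediate
20 | [(3R,4S,5Z)-3-(3,4-dimethoxyphenyl)-4,5-dimethyloct-5-ene-1,7-diyn-1-yl]trimethylsilane (not isolated) | COc1ccc([C@@H]([C@H](C)/C(C)=C\C#C)C#C[Si](C)(C)C)cc1OC | intermediate
21 | (3Z,5S,6S)-6-(3,4-dimethoxyphenyl)-4,5-dimethyloct-3-ene-1,7-diyne | COc1ccc([C@@H]([C@H](C)/C(C)=C\C#C)C#C)cc1OC | intermediate
22 | bis(pinacolato)acetylene | CC1(C)OB(C#CB2OC(C)(C)C(C)(C)O2)OC1(C)C | starting material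
23 | 2,2'-[(5R,6S)-5-(3,4-dimethoxyphenyl)-6,7-dimethyl-5,6-dihydronaphthalene-2,3-diyl]bis(4,4,5,5-tetramethyl-1,3,2-dioxaborolane) | COc1ccc([C@@H]2c3cc(B4OC(C)(C)C(C)(C)O4)c(B4OC(C)(C)C(C)(C)O4)cc3C=C(C)[C@H]2C)cc1OC | intermediate
24 | (5R,6S)-5-(3,4-dimethoxyphenyl)-6,7-dimethyl-5,6-dihydronaphthalene-2,3-diol | COc1ccc([C@@H]2c3cc(O)c(O)cc3C=C(C)[C@H]2C)cc1OC | intermediate
25 | (1R,2S)-1-(3,4-dimethoxyphenyl)-6,7-dimethoxy-2,3-dimethyl-1,2-dihydronaphthalene | COc1ccc([C@@H]2c3cc(OC)c(OC)cc3C=C(C)[C@H]2C)cc1OC | target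

**Total step count:** 16. **Longest linear sequence:** 16 steps (from veratraldehyde).

**Steps most likely to fail**

Step 14. The terminal diyne may oligomerise with itself. The hindered, electron-poor diborylalkyne may enter the cobaltacycle too slowly. C–B bonds may be lost by protodeborylation during the long heating. The fallback sets out from 21 and replaces boron by an oxidisable silicon group. Bis[isopropoxy(dimethyl)silyl]acetylene F1 is made from ethyne-1,2-diylbis(magnesium bromide) and chloro(isopropoxy)dimethylsilane. It is a close, less electron-poor relative of bis(trimethylsilyl)acetylene and can be used in large excess as co-solvent of the cobalt-catalysed cocyclisation. This should give the 6,7-bis[isopropoxy(dimethyl)silyl]dihydronaphthalene F2. Tamao–Fleming oxidation (H2O2, KF, KHCO3, THF–MeOH) then converts both aryl–silicon bonds into aryl–OH bonds, and the route is rejoined at 24.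

Step 13. The basic lithiated diazo compound may deprotonate the Z-enal at the gamma position, which would scramble the alkene geometry. It may also give low conversion to the alkylidene carbene. The fallback sets out from 19 and forms the new carbon–carbon bond under non-basic conditions. Ramirez dibromo-olefination (CBr4, PPh3, CH2Cl2, 0 °C) gives the 1,1-dibromodiene F3. This compound has no acidic carbonyl-activated hydrogen left. Treatment with n-BuLi (2 equiv, THF, −78 °C) converts it into the lithium acetylide F4, and water protonates this to 20. There the route is rejoined, with 20 now isolated and desilylated with K2CO3/MeOH as in the second half of step 13.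

Step 2. The electron-rich arylidene is a weakened acceptor, so conversion may be low, and facial selectivity at the benzylic carbon may be insufficient. The fallback sets out from 3 and gives up catalytic induction for a separation on the auxiliary that the route needs anyway. Uncatalysed 1,4-addition of (trimethylsilyl)ethynylmagnesium bromide (THF, 0 °C) gives the racemic adduct F5. Hydrolysis and decarboxylation as in step 3 give the racemic acid F6. Activation as in step 4 gives the racemic mixed anhydride F7, and acylation of 7 gives 9 together with its (3S)-epimer F8. The two imides are diastereomers and are separated by chromatography or crystallisation, and the route is rejoined at 9.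

**Further compounds**
F1 | step 14 | bis[isopropoxy(dimethyl)silyl]acetylene | CC(C)O[Si](C)(C)C#C[Si](C)(C)OC(C)C
F2 | step 14 | (1R,2S)-1-(3,4-dimethoxyphenyl)-6,7-bis[isopropoxy(dimethyl)silyl]-2,3-dimethyl-1,2-dihydronaphthalene | COc1ccc([C@@H]2c3cc([Si](C)(C)OC(C)C)c([Si](C)(C)OC(C)C)cc3C=C(C)[C@H]2C)cc1OC
F3 | step 13 | [(3R,4S,5Z)-8,8-dibromo-3-(3,4-dimethoxyphenyl)-4,5-dimethylocta-5,7-dien-1-yn-1-yl]trimethylsilane | COc1ccc([C@@H]([C@H](C)/C(C)=C\C=C(Br)Br)C#C[Si](C)(C)C)cc1OC
F4 | step 13 | lithium acetylide of 20 | COc1ccc([C@@H]([C@H](C)/C(C)=C\C#C[Li])C#C[Si](C)(C)C)cc1OC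
F5 | step 2 | racemic 5-[1-(3,4-dimethoxyphenyl)-3-(trimethylsilyl)prop-2-yn-1-yl]-2,2-dimethyl-1,3-dioxane-4,6-dione | COc1ccc(C(C2C(=O)OC(C)(C)OC2=O)C#C[Si](C)(C)C)cc1OC
F6 | step 2 | racemic 3-(3,4-dimethoxyphenyl)-5-(trimethylsilyl)pent-4-ynoic acid | COc1ccc(C(CC(=O)O)C#C[Si](C)(C)C)cc1OC
F7 | step 2 | racemic mixed anhydride of F6 with pivalic acid | COc1ccc(C(CC(=O)OC(=O)C(C)(C)C)C#C[Si](C)(C)C)cc1OC
F8 | step 2 | (4S)-4-benzyl-3-[(3S)-3-(3,4-dimethoxyphenyl)-5-(trimethylsilyl)pent-4-ynoyl]-1,3-oxazolidin-2-one | COc1ccc([C@H](CC(=O)N2C(=O)OC[C@@H]2Cc3ccccc3)C#C[Si](C)(C)C)cc1OC
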